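What struck me first was the slowness: the west run still held 86.7% of its starting material after 2.50 d, yet the new flasks get 6.0 d. So I wanted two times and their ratio: the time in the flask and the life τ of starting material, which is the time divided by minus the natural logarithm of the fraction left.

| flask | starting material | free catalyst | temperature | remark | time |
|---|---|---|---|---|---|
| west | 0.079 M | 1.5 mol% | 70 °C | run made earlier |  |
| north-east | 0.079 M | 2.4 mol% | 92 °C | run made earlier |  |
| east | 0.16 M | 1.1 mol% | 70 °C | run made earlier |  |
| Tuesday's | 0.079 M | 1.1 mol% |  | at 60 °C until 4.0 d, from then on at 100 °C | 6.0 d |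
| Monday's | 0.079 M | 1.1 mol% | 60 °C |  | 6.0 d |
| Thursday's | 0.079 M | 1.1 mol% | 80 °C |  | 6.0 d |
| Saturday's | 0.079 M | 1.1 mol% | 100 °C |  | 6.0 d |

west run (percent of the starting material charged)

| time / d | product / % | starting material / % |
|---|---|---|
| 0.167 | 1.7 | 97.9 |
| 0.333 | 1.4 | 97.4 |
| 0.625 | 1.1 | 95.9 |
| 1.25 | 7.0 | 92.8 |
| 2.50 | 14.6 | 86.7 |

north-east run (percent of the starting material charged)

| time / h | product / % | starting material / % |
|---|---|---|
| 1.33 | 2.5 | 95.5 |
| 2.50 | 7.8 | 89.2 |
| 5.00 | 15.2 | 84.1 |
| 10.0 | 30.0 | 71.0 |
| 20.0 | 51.3 | 48.8 |

east run (percent of the starting material charged)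

| time / d | product / % | starting material / % |
|---|---|---|
| 0.208 | 0 | 98.3 |
| 0.500 | 1.6 | 96.4 |
| 1.04 | 2.3 | 95.0 |
| 1.67 | 6.8 | 93.3 |
| 2.50 | 11.7 | 88.9 |

(each reading ± 1 percentage point)



- the best flask by amount of product, in percent of the starting material charged; "all alike" if 1.5 percentage points covers them all (Tuesday's / Monday's / Thursday's / Saturday's / all alike)
- amount of product at the end, in percent of the starting material charged, Tuesday's
- amount of product at the end, in percent of the starting material charged, Monday's
- amount of product at the end, in percent of the starting material charged, Thursday's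
- amount of product at the end, in percent of the starting material charged, Saturday's

Product and starting material summed close to the charge, so I read lost starting material as product. In the north-east run τ came to 29.2 h from the reading at 10.0 h and 27.9 h from the one at 20.0 h, so I saw no further, slower clock. The east run had twice the concentration of the west run, yet with τ at 17.5 d in the west run and 21.2 d in the east run, τ times loading in mol% differed between them by a ratio of 1.12. I therefore took τ at a given temperature as inverse to the loading in mol%, a rule read from these two runs with their scatter.

From the west run to the north-east run, τ times loading fell by a factor of 9.43. Spreading that factor evenly over the degrees, I reckoned τ at 1.1 mol% as 66.2 d for Monday's, 8.62 d for Thursday's and 1.12 d for Saturday's.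

The number of lives N, time in the flask over τ, is 5.35 for Saturday's. Lives add, so Tuesday's has 1.84. With product as one minus e to the power minus N, I expected 8.66% for Monday's, 50.1% for Thursday's, 84.1% for Tuesday's and 99.5% for Saturday's, which leads.

The forecast also named Saturday's, with 95%, 78% for Tuesday's, 51% for Thursday's and 9% for Monday's. At Saturday's it stood lower than mine: “I shade the 100 °C values down for possible catalyst loss, which is untested there.”

Saturday's led with 99.3%, ahead of Tuesday's 81.5%, Thursday's 53.0% and Monday's 7.27%.

    starting material + free catalyst → catalyst intermediate A (k = 100 L mol⁻¹ h⁻¹, Ea = 75.0 kJ mol⁻¹)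
    catalyst intermediate A → catalyst intermediate B (k = 7.00 h⁻¹, Ea = 113 kJ mol⁻¹)
    catalyst intermediate B → free catalyst + product (k = 8.10 h⁻¹, Ea = 104 kJ mol⁻¹)
    starting material + free catalyst → spent catalyst (k = 0.480 L mol⁻¹ h⁻¹, Ea = 85.0 kJ mol⁻¹)
    (constants at 100 °C)

Saturday's had 0.22% of its starting material left at 6.00 d, and it already held 92.4% product at 3.00 d, where half of N gives 93.1%. For the neighbour of Saturday's charged with 0.28 mol%, N scales to 1.36, which gives 74.3%. That neighbour held 45.8% product, with 78.5% of its catalyst spent.

All runs were generated by integration with made-up constants.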